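**Plan**
- Retrosynthetic cuts: (a) the CH2–CH2 bond between chain carbons C3 and C4 (counted from ring carbon C6), giving a 3-bromopropyl-pyranone and an 8-acetoxyoctyl-borane; (b) chain C1–C2 and (c) ring C6–chain C1, both leading back to symmetric 2,6-dimethoxy-3,5-dimethyl-4-pyranone; (d) ring O1–C2, back to dimethyl 2,4-dimethyl-3-oxoglutarate.
- Enabling features: C3 and C4 are unbranched, unfunctionalised methylenes; C4–C11 with its acetate is exactly the anti-Markovnikov hydroboration adduct of oct-7-enyl acetate; C3 lies two carbons beyond the acidic C6–CH3 position; the 3,5-dimethyl-4-pyranone ring has a latent mirror plane through O1 and C4=O, broken only by OMe versus alkyl at C2/C6.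
- Forward order: the pyranone ring is closed first (step 2), then desymmetrised and extended to the C3 bromide in one flask from three components (step 3); the acetate arm is made separately (step 4) and the chain is joined last, without protecting groups (step 5).
- Stereochemistry: the target has no stereocentre and no configured double bond; the two stereocentres of 2 are destroyed in step 2.

Key step: step 5

**Route**

Step 1
Reactants: 1 dimethyl 3-oxopentanedioate
Product: 2 dimethyl 2,4-dimethyl-3-oxopentanedioate (meso/dl mixture)
Conditions: MeI (2.1 equiv), K2CO3, acetone, reflux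
Reagents that add atoms: iodomethane, CI
Why: Each doubly activated methylene of the β-keto diester should be C-methylated once by enolate alkylation under mild carbonate conditions, and the diastereomer mixture is of no consequence because both centres become sp2 in step 2.

Step 2
Reactants: 2 dimethyl 2,4-dimethyl-3-oxopentanedioate
Product: 3 2,6-dimethoxy-3,5-dimethyl-4H-pyran-4-one
Conditions: oleum (20% SO3 in H2SO4), 0 °C to rt; ice, then NaHCO3
Reagents that add atoms: none
Why: In the strongly dehydrating acid the bis-enol form should close the ring at O1–C2 by attack of one ester-enol oxygen on the activated second ester carbon and lose water (not methanol) to give the aromatic 4-hydroxypyrylium, which is the acid cyclodehydration known for 3-oxoglutarate and 3,5-dioxo esters.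

Step 3
Reactants: 3 2,6-dimethoxy-3,5-dimethyl-4H-pyran-4-one
Product: 6 2-(3-bromopropyl)-6-methoxy-3,5-dimethyl-4H-pyran-4-one, via 2-methoxy-3,5,6-trimethyl-4H-pyran-4-one 4 (not isolated), via lithium dienolate 5 (not isolated)
Conditions: MeLi (1.05 equiv), THF, −78 to −20 °C; LiHMDS (1.2 equiv), −78 °C; cannulation into BrCH2CH2OTf (2.5 equiv), THF, −78 °C; aq. NH4Cl
Reagents that add atoms: methyllithium, [Li]C; 2-bromoethyl trifluoromethanesulfonate, BrCCOS(=O)(=O)C(F)(F)F
Why: Conjugate addition–elimination of MeLi at the ketene-acetal carbon C2 of the vinylogous carbonate should replace one methoxy group, LiHMDS should then remove a proton from the new C6–CH3 group, and the extended dienolate should react at its exocyclic carbon with the triflate end of the bis-electrophile (triflate being far the better leaving group), a one-flask desymmetrisation/lateral alkylation of a type with close precedent for α,α'-dialkoxy-γ-pyranones; inverse addition into excess triflate keeps base away from the product.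

Step 4
Reactants: 7 oct-7-en-1-ol
Product: 8 oct-7-en-1-yl acetate
Conditions: Ac2O, pyridine, DMAP (cat.), CH2Cl2, 0 °C to rt
Reagents that add atoms: acetic anhydride, CC(=O)OC(C)=O
Why: DMAP-catalysed acylation of a primary alcohol is routine and leaves the terminal alkene untouched.

Step 5
Reactants: 8 oct-7-en-1-yl acetate; 6 2-(3-bromopropyl)-6-methoxy-3,5-dimethyl-4H-pyran-4-one
Product: 10 11-(6-methoxy-3,5-dimethyl-4-oxo-4H-pyran-2-yl)undecyl acetate, via 8-(9-borabicyclo[3.3.1]nonan-9-yl)octyl acetate 9 (not isolated)
Conditions: 8 (1.4 equiv), 9-BBN (1.3 equiv), THF, 0 °C to rt; then 6 (1.0 equiv), Pd(OAc)2 (4 mol%), PCy3 (8 mol%), K3PO4·H2O (1.3 equiv), THF, rt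
Reagents that add atoms: none
Why: 9-BBN should add to the terminal C7=C8 double bond of 8 through a four-centre transition state with boron on the terminal carbon, so that borane 9 carries exactly the 8-acetoxyoctyl group. Pd(0)/PCy3 should then insert into the primary C–Br bond of 6 by an SN2-type oxidative addition, the hydroxy-borate formed from 9 and K3PO4·H2O should transfer its primary alkyl group to palladium, and reductive elimination should form the C(sp3)–C(sp3) bond between chain carbons C3 and C4. The closest known reaction type is the B-alkyl Suzuki–Miyaura coupling of primary alkyl bromides bearing β-hydrogens with alkyl-9-BBN reagents under palladium/trialkylphosphine catalysis. No ring is closed and no stereocentre is formed. The step needs terminal regioselectivity in the hydroboration (secured by the bulk of 9-BBN at a monosubstituted alkene), coupling ahead of β-hydride elimination (secured by the bulky, electron-rich PCy3), and survival of the acetate, the methoxy-pyranone and the acidic C1 methylene next to the ring (secured by the mild hydrated phosphate base at room temperature and by adding 6 only after a slight excess of alkene has consumed all B–H).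

**Compound list**
1 | dimethyl 3-oxopentanedioate | COC(=O)CC(=O)CC(=O)OC | starting material
2 | dimethyl 2,4-dimethyl-3-oxopentanedioate (meso/dl mixture) | COC(=O)C(C)C(=O)C(C)C(=O)OC | intermediate
3 | 2,6-dimethoxy-3,5-dimethyl-4H-pyran-4-one | COc1oc(OC)c(C)c(=O)c1C | intermediate
4 | 2-methoxy-3,5,6-trimethyl-4H-pyran-4-one (formed in the flask, not isolated) | COc1oc(C)c(C)c(=O)c1C | intermediate
5 | lithium 6-methoxy-3,5-dimethyl-2-methylidene-2H-pyran-4-olate (lateral lithium dienolate of 4, not isolated) | C=C1OC(OC)=C(C)C(O[Li])=C1C | intermediate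
6 | 2-(3-bromopropyl)-6-methoxy-3,5-dimethyl-4H-pyran-4-one | COc1oc(CCCBr)c(C)c(=O)c1C | intermediate
7 | oct-7-en-1-ol | C=CCCCCCCO | starting material
8 | oct-7-en-1-yl acetate | C=CCCCCCCOC(C)=O | intermediate
9 | 8-(9-borabicyclo[3.3.1]nonan-9-yl)octyl acetate (not isolated) | CC(=O)OCCCCCCCCB1C2CCCC1CCC2 | intermediate
10 | 11-(6-methoxy-3,5-dimethyl-4-oxo-4H-pyran-2-yl)undecyl acetate | COc1oc(CCCCCCCCCCCOC(C)=O)c(C)c(=O)c1C | target

**Count**
Total steps: 5. Longest linear sequence: 4 (steps 1, 2, 3, 5).

**Steps most likely to fail**

Step 3. The processes at risk are a second substitution or a carbonyl addition by MeLi, O- instead of C-alkylation of dienolate 5 by the hard triflate, and proton transfer from the product to 5 followed by closure of a cyclopropane. The fallback sets out from 3 and comes back at 6. It uses a sulfone-stabilised nucleophile, whose adduct is deprotonated in the flask and so protected from a second attack. Lithiated methyl phenyl sulfone (2 equiv, THF, −78 °C) should convert 3 into 2-methoxy-3,5-dimethyl-6-[(phenylsulfonyl)methyl]-4H-pyran-4-one F1. Alkylation of its stabilised anion (K2CO3, NaI, DMF, 60 °C) with (2-bromoethoxy)(tert-butyl)dimethylsilane should give racemic 2-[3-(tert-butyldimethylsilyloxy)-1-(phenylsulfonyl)propyl]-6-methoxy-3,5-dimethyl-4H-pyran-4-one F2. Reductive desulfonylation (SmI2, THF/MeOH, −78 °C, or aluminium amalgam) should give 2-[3-(tert-butyldimethylsilyloxy)propyl]-6-methoxy-3,5-dimethyl-4H-pyran-4-one F3. TBAF in THF should release 2-(3-hydroxypropyl)-6-methoxy-3,5-dimethyl-4H-pyran-4-one F4, and CBr4/PPh3 (CH2Cl2, 0 °C) should convert it into 6.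

Step 5. The process at risk is slow transmetalation, so that β-hydride elimination, or base-induced 3-exo closure of the bromopropyl arm onto the deprotonated C1 position, overtakes the coupling. The fallback sets out from 3 and comes back at 10; it makes the same C3–C4 bond as an alkene by cross-metathesis. Compound 3 is treated as in step 3, but dienolate 5 is trapped with allyl bromide to give 2-(but-3-en-1-yl)-6-methoxy-3,5-dimethyl-4H-pyran-4-one F5. Commercial non-8-en-1-ol is acetylated as in step 4 to non-8-en-1-yl acetate F6. Cross-metathesis of F5 with an excess of F6 (second-generation ruthenium NHC benzylidene catalyst, CH2Cl2, 40 °C) should give (E)-11-(6-methoxy-3,5-dimethyl-4-oxo-4H-pyran-2-yl)undec-8-en-1-yl acetate F7; the E isomer is expected to predominate and any Z isomer serves equally. Hydrogenation (H2, Pd/C, EtOAc, rt) should then give 10.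

Step 2. The process at risk is hydrolysis of a methoxy group or decomposition in oleum in place of clean loss of water. The fallback sets out from 2 and comes back at 4; it is the classical route through a 4-hydroxy-2-pyranone and avoids the symmetric pyranone. Halide-induced loss of one methoxycarbonyl group from 2 (Krapcho conditions: LiCl, wet DMSO, 140 °C, stopped at partial conversion) should give methyl 2-methyl-3-oxopentanoate F8. Its dianion (NaH, then n-BuLi, THF, 0 °C) should be acylated at C4 by N-methoxy-N-methylacetamide to give methyl 2,4-dimethyl-3,5-dioxohexanoate F9. DBU (toluene, reflux) should close the ring to 4-hydroxy-3,5,6-trimethyl-2H-pyran-2-one F10. Methylation at the lactone carbonyl oxygen with methyl fluorosulfonate or methyl triflate (CH2Cl2, rt; then aq. NaHCO3) should give 4, which is then isolated and enters step 3 at the LiHMDS stage.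

**Further compounds**
F1 | step 3 | 2-methoxy-3,5-dimethyl-6-[(phenylsulfonyl)methyl]-4H-pyran-4-one | COc1oc(CS(=O)(=O)c2ccccc2)c(C)c(=O)c1C
F2 | step 3 | 2-[3-(tert-butyldimethylsilyloxy)-1-(phenylsulfonyl)propyl]-6-methoxy-3,5-dimethyl-4H-pyran-4-one (racemic) | COc1oc(C(CCO[Si](C)(C)C(C)(C)C)S(=O)(=O)c2ccccc2)c(C)c(=O)c1C
F3 | step 3 | 2-[3-(tert-butyldimethylsilyloxy)propyl]-6-methoxy-3,5-dimethyl-4H-pyran-4-one | COc1oc(CCCO[Si](C)(C)C(C)(C)C)c(C)c(=O)c1C
F4 | step 3 | 2-(3-hydroxypropyl)-6-methoxy-3,5-dimethyl-4H-pyran-4-one | COc1oc(CCCO)c(C)c(=O)c1C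
F5 | step 5 | 2-(but-3-en-1-yl)-6-methoxy-3,5-dimethyl-4H-pyran-4-one | COc1oc(CCC=C)c(C)c(=O)c1C
F6 | step 5 | non-8-en-1-yl acetate | C=CCCCCCCCOC(C)=O
F7 | step 5 | (E)-11-(6-methoxy-3,5-dimethyl-4-oxo-4H-pyran-2-yl)undec-8-en-1-yl acetate | COc1oc(CC/C=C/CCCCCCCOC(C)=O)c(C)c(=O)c1C
F8 | step 2 | methyl 2-methyl-3-oxopentanoate (racemic) | CCC(=O)C(C)C(=O)OC
F9 | step 2 | methyl 2,4-dimethyl-3,5-dioxohexanoate (diastereomer mixture) | CC(=O)C(C)C(=O)C(C)C(=O)OC
F10 | step 2 | 4-hydroxy-3,5,6-trimethyl-2H-pyran-2-one | Cc1oc(=O)c(C)c(O)c1C
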